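(The runs stem from a simulated flask with made-up constants, noise included.)

The green run, with twice the added ligand of the red flask, stands at 66.3 % target after 50.0 min and the red flask at 67.2 % after 40.0 min, so you see two curves that stop close together.

| flask | starting material | reagent | free catalyst | added ligand | remark |
|---|---|---|---|---|---|
| red | 0.011 M | 0.0132 M | 44 µM | 26 µM | the very flask that is asked about, followed so far |
| green | 0.011 M | 0.0132 M | 44 µM | 52 µM | run made earlier |
| flask | 0.011 M | 0.0132 M | 44 µM | 26 µM |  |

| red: time / min | red: target / % | green: time / min | green: target / % |
|---|---|---|---|
| 8.00 | 22.9 | 12.0 | 30.6 |
| 15.0 | 38.6 | 25.0 | 53.1 |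
| 25.0 | 56.2 | 30.0 | 57.6 |
| 30.0 | 61.5 | 50.0 | 66.3 |
| 40.0 | 67.2 | 60.0 | 65.4 |

(readings scatter by 0.5 percentage points)

- no earlier run changes the charge of free catalyst; that part of a forecast is a guess
- no earlier run changes the charge of reagent; that part of a forecast is a guess

1. apparent order in free catalyst when 30 % of the starting material are converted (percent change of the rate of making target for one percent more free catalyst charged)
2. apparent order in reagent when 30 % of the starting material are converted (percent change of the rate of making target for one percent more reagent charged)

Write the balance of the starting material, the smaller charge, and assume that each target takes one reagent: one minus the red flask's last target reading times the ratio of the starting material charge to the reagent charge gives 0.440, which I call the leftover fraction, the part of the reagent charge that the stop leaves unused. A value above zero says that, on that assumption, the red flask stops with reagent in hand, so I read the missing 33 percentage points of the starting material as lost by a path that gives no target, and I take that path to use no reagent. One number is not enough, though: it says nothing of how the rate follows reagent at 30 % conversion. No earlier run changes the charge of reagent or of free catalyst, so my own commitment, an order towards one in reagent and near one in free catalyst, is a guess.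

The forecast gives 0.9 in free catalyst and 0.2 in reagent, holding that “something stoichiometric probably runs out, most likely reagent consumed beyond 1:1”, so it parts from my reckoning on reagent.

The flask gives 0.96 in free catalyst and 0.79 in reagent, which puts the forecast within tolerance on free catalyst and low by a factor of 3.95 on reagent.

    starting material + free catalyst ⇌ catalyst intermediate A (K = 6940 L mol⁻¹, k = 2.60 × 10⁵ L mol⁻¹ min⁻¹)
    reagent + catalyst intermediate A → catalyst intermediate B (k = 854 L mol⁻¹ min⁻¹)
    catalyst intermediate B → free catalyst + target (k = 27.1 min⁻¹)
    2 starting material → homo dimer (k = 2.41 L mol⁻¹ min⁻¹)
    free catalyst + added ligand ⇌ idle complex (K = 8.08 × 10⁵ L mol⁻¹, k = 15100 L mol⁻¹ min⁻¹)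

After 80.0 min the red flask holds 43.9 % of its reagent, against the leftover fraction of 0.440, with starting material, the limiting reagent, at 0 % and homo dimer at 32.7 %; the same balance on the green reading after 50.0 min gives 0.448. When 30 % is converted, after 4.41 min, catalyst intermediate A, the resting state, holds 70.0 % of the catalyst, more than free catalyst at 1.66 %. After 12.4 min that intermediate falls back 4.6 times faster than it goes on with reagent.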